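A Q cannot both begin a chain and end up in Q2, so the charge of Q has to be split between those two accounts before a chain length means anything.

common to all: X 0.0900 M; Q 170 mM; time 30 s

| flask | E |
|---|---|
| Wednesday's | 3.0 M |
| Sunday's | 1.5 M |

    E + Q → D + G (k1 = 0.41 M⁻¹ s⁻¹)
    E + D → G + D, rate k2*[D]*[E] (k2 = 0.16 M⁻¹ s⁻¹)
    D + X → D.X (k3 = 0.15 M⁻¹ s⁻¹)
    2 Q → Q2 (k4 = 2.7 M⁻¹ s⁻¹)

1. which of the two ends with the longer chains by the average number of monomer units in a chain (chains begun, living or dead) ("neither" if they lie within 10%) (Wednesday's / Sunday's / neither)
2. average number of monomer units in a chain (chains begun, living or dead) at the end, Wednesday's
3. average number of monomer units in a chain (chains begun, living or dead) at the end, Sunday's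

- two of one species on the left: rate k times its square, two consumed each time
- the average divides the monomer in chains by the number of chains begun, living and dead together
- run time (Wednesday's): 30 s

E is the monomer, Q starts chains, D is a living chain, X caps it as D.X, and G counts monomer in chains. Open the ledger on Q, the limiting reagent. Even in Sunday's flask, which holds less E than Wednesday's, the starting step alone halves Q in 1.13 s at the charged E, far shorter than the 30 s of the run, so these books close early.

There are two entries. Let r be the rate at which dimerisation removes Q, two per turn, over the rate at which the starting step removes it. At the charge, r is 0.746 for Wednesday's and 1.49 for Sunday's. Holding E at its charge and integrating both withdrawals together books ln(1 + r)/r of the Q to chains and the remainder to Q2, which gives 74.7% for Wednesday's and 61.2% for Sunday's.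

But each chain begun takes one E, so while Q lasts E stands lower, on average by about half of those chains. Put that lowered E back into r and go round again: Wednesday's gives 74.3% and Sunday's 60.4%. This is the chain share, the fraction of the Q charge that begins a chain.

Dividing the E charged by the chains begun gives a ceiling on the average: 23.7 for Wednesday's and 14.6 for Sunday's. The average is that ceiling times the fraction of E converted, which I leave unreckoned. If the two flasks convert comparable fractions, Wednesday's ends longer.

The forecast also says Wednesday's, with 10 (9.5 to 10.5) against 5.5 (5.2 to 5.8), holding that “Q is gone within a few seconds”.

The flasks give 9.98 for Wednesday's and 5.48 for Sunday's.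

In Sunday's flask at 13.1 s, the half-life of Q by the starting step is 1.4 s, far shorter than the 49 s of E by growth. In the same flask, half of the starting turnover up to the end of the run is done by 0.806 s, much earlier than half of the growth turnover at 13.1 s. Dividing the E found in G by the chains begun, the chain share of the Q charge, gives 9.99 for Wednesday's and 5.49 for Sunday's. A neighbour of Sunday's charged with 0.38 M of E has, after the same two rounds, a chain share of 31.4%. With 28.9% of its E in G, that makes 2.06, and the flask reads 2.07.

The rate constants were set for the occasion; the flask was simulated.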